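**Strategy.** Everything rests on cutting ring A at C3a–C7a and C4–C5. In benzofuran numbering, C7a–C7–C6–C5 (O1 on C7a, ketone at C6, methoxy on C5) is a latent 1-alkoxy-3-silyloxy-4-methoxy diene carried on O1, and quaternary C3a with C4 is a latent 2-substituted acrylate whose ester carbon becomes the allyl CH2. One thermal intramolecular Diels–Alder reaction therefore forms both bonds, closes rings A and B together and sets C3a from the C2/C3 stereodiad. Its precursor is the anti-(3R,4R) tert-butyl 4-aryl-3-methyl-2-methylidenebutanoate whose carbinol oxygen (future O1) bears a (1E,3Z)-3-silyloxy-4-methoxybutadienyl group, made by asymmetric crotylboration, oxa-Michael addition and silylation.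

Key step: step 6

Remark: tert-butyl but-2-ynoate, pinacol (iodomethyl)boronate and N,2-dimethoxy-N-methylacetamide are taken as catalogue chemicals; ring atoms are numbered as in benzofuran (O1, C2 aryl, C3 methyl, C3a, C4, C5 methoxy, C6, C7, C7a; ring A the carbocycle, ring B the oxygen ring).

**Step 1**
Reactants: 1 tert-butyl but-2-ynoate; 2 2-(iodomethyl)-4,4,5,5-tetramethyl-1,3,2-dioxaborolane
Product: 4 tert-butyl (Z)-2-[(4,4,5,5-tetramethyl-1,3,2-dioxaborolan-2-yl)methyl]but-2-enoate, via α-alumino enoate 3 (not isolated)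
Conditions: iBu2AlH, HMPA, THF, 0 °C; then 2, 0 °C to rt
Reagents that add atoms: none
Why: Conjugate hydroalumination of the ynoate by the iBu2AlH–HMPA complex gives the α-alumino enoate 3 (equilibrating with its aluminium allenoate form), and its α-carbon is alkylated by the iodomethylboronate (boron ate complex, 1,2-shift with loss of iodide) on the side away from the γ-methyl, so CH2B and CH3 end trans on the double bond, the E-crotyl arrangement that an anti-selective crotylboration needs.

**Step 2**
Reactants: 4 tert-butyl (Z)-2-[(4,4,5,5-tetramethyl-1,3,2-dioxaborolan-2-yl)methyl]but-2-enoate; 5 3,4,5-trimethoxybenzaldehyde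
Product: 6 tert-butyl (3R,4R)-4-hydroxy-3-methyl-2-methylidene-4-(3,4,5-trimethoxyphenyl)butanoate (anti)
Conditions: (R)-TRIP [(R)-3,3'-bis(2,4,6-triisopropylphenyl)-1,1'-binaphthyl-2,2'-diyl hydrogen phosphate] (10 mol%), 4 Å molecular sieves, PhMe, 0 °C to rt; aq. NaHCO3 work-up
Reagents that add atoms: none
Why: Chiral-phosphoric-acid-catalysed crotylboration through a closed chair transition state, in which the methyl group trans to CH2B sits equatorial and gives the anti pair, the acid (hydrogen-bonded to a boronate oxygen and to the formyl hydrogen) exposes the Re face of the aldehyde so that the carbinol carbon and hence the methyl-bearing carbon are both R (the antipodal acid is used if the ester-bearing reagent reverses the facial sense), and the tert-butyl ester keeps the γ-hydroxy ester from lactonising.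

**Step 3**
Reactants: 7 N,2-dimethoxy-N-methylacetamide; 8 ethynylmagnesium bromide
Product: 9 1-methoxybut-3-yn-2-one
Conditions: HC≡CMgBr, THF, −78 to 0 °C; inverse quench into cold 1 M aq. HCl; used as a solution
Reagents that add atoms: none
Why: Weinreb ketone synthesis, in which the N-methoxy-N-methylamide takes up exactly one equivalent of the alkynyl Grignard reagent and the cold acidic quench protonates the released amine before it can add to the ynone.

**Step 4**
Reactants: 6 tert-butyl (3R,4R)-4-hydroxy-3-methyl-2-methylidene-4-(3,4,5-trimethoxyphenyl)butanoate; 9 1-methoxybut-3-yn-2-one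
Product: 10 tert-butyl (3R,4R)-4-{[(1E)-4-methoxy-3-oxobut-1-en-1-yl]oxy}-3-methyl-2-methylidene-4-(3,4,5-trimethoxyphenyl)butanoate
Conditions: DABCO (10 mol%), CH2Cl2, 0 °C to rt
Reagents that add atoms: none
Why: Tertiary-amine-catalysed oxa-Michael addition of the secondary alcohol to the terminal ynone gives the thermodynamically favoured E-β-alkoxy enone under conditions too mild for lactonisation or for attack on the hindered tert-butyl 2-alkylacrylate, and no stereocentre is touched.

**Step 5**
Reactants: 10 tert-butyl (3R,4R)-4-{[(1E)-4-methoxy-3-oxobut-1-en-1-yl]oxy}-3-methyl-2-methylidene-4-(3,4,5-trimethoxyphenyl)butanoate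
Product: 11 tert-butyl (3R,4R)-4-{[(1E,3Z)-3-(tert-butyldimethylsilyloxy)-4-methoxybuta-1,3-dien-1-yl]oxy}-3-methyl-2-methylidene-4-(3,4,5-trimethoxyphenyl)butanoate
Conditions: TBSOTf, Et3N, Et2O, −78 to 0 °C; filtration through Et3N-deactivated alumina, used directly
Reagents that add atoms: tert-butyldimethylsilyl trifluoromethanesulfonate, CC(C)(C)[Si](C)(C)OS(=O)(=O)C(F)(F)F
Why: Soft enolisation (silyl triflate and amine) of the vinylogous ester at its only acidic position, the methoxymethyl group, gives the cross-conjugated 2-silyloxy diene with silyloxy and methoxy cis on the new double bond (Z), leaves the E-enol ether and both stereocentres untouched, and is fast enough at low temperature to spare the tert-butyl ester.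

**Step 6**
Reactants: 11 tert-butyl (3R,4R)-4-{[(1E,3Z)-3-(tert-butyldimethylsilyloxy)-4-methoxybuta-1,3-dien-1-yl]oxy}-3-methyl-2-methylidene-4-(3,4,5-trimethoxyphenyl)butanoate
Product: 12 tert-butyl (2R,3R,3aS,5R,7aR)-6-(tert-butyldimethylsilyloxy)-5-methoxy-3-methyl-2-(3,4,5-trimethoxyphenyl)-2,3,4,5-tetrahydro-1-benzofuran-3a(7aH)-carboxylate (cis-fused; C6=C7 silyl enol ether; ester cis to the C3 methyl and to H7a; aryl trans to methyl; methoxy trans to the ester)
Conditions: PhMe (0.01 M), BHT (cat.), Et3N (cat.), base-washed sealed tube, 120 °C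
Reagents that add atoms: none
Why: The step is a concerted but asynchronous normal-demand [4+2] cycloaddition in which the diene terminus C5, made nucleophilic by O1 and the silyloxy group, bonds to the acrylate β-carbon C4 slightly ahead of C7a–C3a, so electronic regiochemistry and tether agree. The closest known reaction type is the type 1 intramolecular Diels–Alder reaction of 1-alkoxy-3-silyloxy dienes with acrylates across a three-atom tether. Ring A closes as the six-membered cycloadduct ring and ring B as the five-membered ring spanned by O1–C2–C3 through the C7a–C3a bond. C3a is controlled by C3: with aryl and methyl pseudoequatorial on the forming ring B and the C3–H bond turned toward the C3a=C4 methylene (allylic 1,3-strain), the diene reaches the face that leaves the ester cis to the C3 methyl, while C7a follows from the tether-endo (cis-fused) approach and C5 from suprafacial addition with the methoxy group outside on the diene, hence cis to O1. The only selectivity the route needs is this acrylate face, because C7a becomes trigonal in step 11 and C5 is an epimerisable α-keto position, so a trans-fused adduct would converge on the same target. Dilution, base-washed glass and a radical inhibitor protect the acid-sensitive silyloxy diene and the acrylate until they cyclise.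

**Step 7**
Reactants: 12 tert-butyl (2R,3R,3aS,5R,7aR)-6-(tert-butyldimethylsilyloxy)-5-methoxy-3-methyl-2-(3,4,5-trimethoxyphenyl)-2,3,4,5-tetrahydro-1-benzofuran-3a(7aH)-carboxylate
Product: 13 [(2R,3R,3aR,5R,7aR)-6-(tert-butyldimethylsilyloxy)-5-methoxy-3-methyl-2-(3,4,5-trimethoxyphenyl)-2,3,4,5-tetrahydro-1-benzofuran-3a(7aH)-yl]methanol
Conditions: LiAlH4, THF, 0 °C to rt; then H2O, aq. NaOH
Reagents that add atoms: none
Why: Hydride reduction of the ester (LiAlH4) gives the neopentyl primary alcohol, and the basic medium and work-up leave the silyl enol ether that masks the C6 ketone and all stereocentres intact.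

**Step 8**
Reactants: 13 [(2R,3R,3aR,5R,7aR)-6-(tert-butyldimethylsilyloxy)-5-methoxy-3-methyl-2-(3,4,5-trimethoxyphenyl)-2,3,4,5-tetrahydro-1-benzofuran-3a(7aH)-yl]methanol
Product: 14 (2R,3R,3aS,5R,7aR)-6-(tert-butyldimethylsilyloxy)-5-methoxy-3-methyl-2-(3,4,5-trimethoxyphenyl)-2,3,4,5-tetrahydro-1-benzofuran-3a(7aH)-carbaldehyde
Conditions: Dess–Martin periodinane, pyridine, CH2Cl2, 0 °C
Reagents that add atoms: none
Why: Buffered Dess–Martin oxidation gives the aldehyde, which has no α-hydrogen and so cannot epimerise or enolise, while pyridine takes up the acetic acid that would otherwise hydrolyse the silyl enol ether.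

**Step 9**
Reactants: 14 (2R,3R,3aS,5R,7aR)-6-(tert-butyldimethylsilyloxy)-5-methoxy-3-methyl-2-(3,4,5-trimethoxyphenyl)-2,3,4,5-tetrahydro-1-benzofuran-3a(7aH)-carbaldehyde; 15 vinylmagnesium bromide
Product: 17 methyl 1-[(2R,3R,5R,7aR)-6-(tert-butyldimethylsilyloxy)-5-methoxy-3-methyl-2-(3,4,5-trimethoxyphenyl)-2,3,4,5-tetrahydro-1-benzofuran-3a(7aH)-yl]prop-2-en-1-yl carbonate (ring configuration as in 12; carbinol carbon as a mixture of epimers), via bromomagnesium alkoxide 16 (not isolated)
Conditions: CH2=CHMgBr, THF, −78 °C; then ClCO2Me, −78 to 0 °C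
Reagents that add atoms: methyl chloroformate, COC(=O)Cl
Why: Grignard 1,2-addition of the vinyl group to the non-enolisable aldehyde is followed by acylation of the magnesium alkoxide 16 in the same flask, the new carbinol centre may form as either epimer because it becomes CH2 in step 10, and the medium stays basic throughout.

**Step 10**
Reactants: 17 methyl 1-[(2R,3R,5R,7aR)-6-(tert-butyldimethylsilyloxy)-5-methoxy-3-methyl-2-(3,4,5-trimethoxyphenyl)-2,3,4,5-tetrahydro-1-benzofuran-3a(7aH)-yl]prop-2-en-1-yl carbonate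
Product: 18 tert-butyl{[(2R,3R,3aR,5R,7aR)-5-methoxy-3-methyl-3a-(prop-2-en-1-yl)-2-(3,4,5-trimethoxyphenyl)-2,3,3a,4,5,7a-hexahydro-1-benzofuran-6-yl]oxy}dimethylsilane
Conditions: Pd(OAc)2 (5 mol%), PBu3 (20 mol%), HCO2H, Et3N (excess), THF, 50 °C
Reagents that add atoms: none
Why: In this Tsuji–Trost-type formate reduction, zerovalent palladium ionises the allylic carbonate to a π-allyl complex, formate replaces methoxide and loses CO2, and the hydride passes from palladium (held at the unhindered terminus) to the substituted allyl carbon, which gives the terminal alkene, removes the carbinol centre and leaves the silyl enol ether untouched.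

**Step 11**
Reactants: 18 tert-butyl{[(2R,3R,3aR,5R,7aR)-5-methoxy-3-methyl-3a-(prop-2-en-1-yl)-2-(3,4,5-trimethoxyphenyl)-2,3,3a,4,5,7a-hexahydro-1-benzofuran-6-yl]oxy}dimethylsilane
Product: 21 (2R,3R,3aR,5R)-5-methoxy-3-methyl-3a-(prop-2-en-1-yl)-2-(3,4,5-trimethoxyphenyl)-3,3a,4,5-tetrahydro-1-benzofuran-6(2H)-one, via α-phenylselanyl ketone 19 (not isolated), via selenoxide 20 (not isolated)
Conditions: PhSeCl (1.0 equiv), CH2Cl2, −78 °C; then 30% aq. H2O2, pyridine, 0 °C to rt (then DBU cat., rt, only if a C5 epimer is present)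
Reagents that add atoms: none
Why: α-Selenenylation of the regiodefined silyl enol ether at C7, oxidation to the selenoxide and syn-elimination with H7a (the only β-hydrogen) install the C7=C7a bond of the vinylogous ester; selenium is used instead of a divalent-palladium dehydrogenation because a γ-allyl silyl enol ether is set up for palladium-mediated cycloalkenylation, the C5 methoxy group stays equatorial (trans to the axial allyl group), and C2, C3 and C3a are untouched.

**Compound list**
1 | tert-butyl but-2-ynoate | CC#CC(=O)OC(C)(C)C | starting material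
2 | 2-(iodomethyl)-4,4,5,5-tetramethyl-1,3,2-dioxaborolane (pinacol iodomethylboronate) | ICB1OC(C)(C)C(C)(C)O1 | starting material
3 | tert-butyl (E)-2-(diisobutylalumanyl)but-2-enoate (α-alumino enoate; Al cis to H3, trans to methyl) | C/C=C(/[Al](CC(C)C)CC(C)C)C(=O)OC(C)(C)C | intermediate (not isolated)
4 | tert-butyl (Z)-2-[(4,4,5,5-tetramethyl-1,3,2-dioxaborolan-2-yl)methyl]but-2-enoate (methyl cis to ester, trans to CH2B) | C/C=C(/CB1OC(C)(C)C(C)(C)O1)C(=O)OC(C)(C)C | intermediate
5 | 3,4,5-trimethoxybenzaldehyde | COc1cc(C=O)cc(OC)c1OC | starting material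
6 | tert-butyl (3R,4R)-4-hydroxy-3-methyl-2-methylidene-4-(3,4,5-trimethoxyphenyl)butanoate (anti) | C=C(C(=O)OC(C)(C)C)[C@@H](C)[C@@H](O)c1cc(OC)c(OC)c(OC)c1 | intermediate
7 | N,2-dimethoxy-N-methylacetamide | COCC(=O)N(C)OC | starting material
8 | ethynylmagnesium bromide | C#C[Mg]Br | starting material
9 | 1-methoxybut-3-yn-2-one | COCC(=O)C#C | intermediate
10 | tert-butyl (3R,4R)-4-{[(1E)-4-methoxy-3-oxobut-1-en-1-yl]oxy}-3-methyl-2-methylidene-4-(3,4,5-trimethoxyphenyl)butanoate | C=C(C(=O)OC(C)(C)C)[C@@H](C)[C@@H](O/C=C/C(=O)COC)c1cc(OC)c(OC)c(OC)c1 | intermediate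
11 | tert-butyl (3R,4R)-4-{[(1E,3Z)-3-(tert-butyldimethylsilyloxy)-4-methoxybuta-1,3-dien-1-yl]oxy}-3-methyl-2-methylidene-4-(3,4,5-trimethoxyphenyl)butanoate (Diels–Alder precursor) | C=C(C(=O)OC(C)(C)C)[C@@H](C)[C@@H](O/C=C/C(O[Si](C)(C)C(C)(C)C)=C/OC)c1cc(OC)c(OC)c(OC)c1 | intermediate
12 | tert-butyl (2R,3R,3aS,5R,7aR)-6-(tert-butyldimethylsilyloxy)-5-methoxy-3-methyl-2-(3,4,5-trimethoxyphenyl)-2,3,4,5-tetrahydro-1-benzofuran-3a(7aH)-carboxylate (cis-fused cycloadduct) | CC(C)(C)OC(=O)[C@]12C[C@@H](OC)C(O[Si](C)(C)C(C)(C)C)=C[C@H]1O[C@@H](c1cc(OC)c(OC)c(OC)c1)[C@@H]2C | intermediate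
13 | [(2R,3R,3aR,5R,7aR)-6-(tert-butyldimethylsilyloxy)-5-methoxy-3-methyl-2-(3,4,5-trimethoxyphenyl)-2,3,4,5-tetrahydro-1-benzofuran-3a(7aH)-yl]methanol | OC[C@]12C[C@@H](OC)C(O[Si](C)(C)C(C)(C)C)=C[C@H]1O[C@@H](c1cc(OC)c(OC)c(OC)c1)[C@@H]2C | intermediate
14 | (2R,3R,3aS,5R,7aR)-6-(tert-butyldimethylsilyloxy)-5-methoxy-3-methyl-2-(3,4,5-trimethoxyphenyl)-2,3,4,5-tetrahydro-1-benzofuran-3a(7aH)-carbaldehyde | O=C[C@]12C[C@@H](OC)C(O[Si](C)(C)C(C)(C)C)=C[C@H]1O[C@@H](c1cc(OC)c(OC)c(OC)c1)[C@@H]2C | intermediate
15 | vinylmagnesium bromide | C=C[Mg]Br | starting material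
16 | bromomagnesium alkoxide of the vinyl carbinol on C3a (ring configuration as in 12; carbinol epimers) | C=CC(O[Mg]Br)[C@]12C[C@@H](OC)C(O[Si](C)(C)C(C)(C)C)=C[C@H]1O[C@@H](c1cc(OC)c(OC)c(OC)c1)[C@@H]2C | intermediate (not isolated)
17 | methyl 1-[(2R,3R,5R,7aR)-6-(tert-butyldimethylsilyloxy)-5-methoxy-3-methyl-2-(3,4,5-trimethoxyphenyl)-2,3,4,5-tetrahydro-1-benzofuran-3a(7aH)-yl]prop-2-en-1-yl carbonate (ring configuration as in 12; carbinol epimers) | C=CC(OC(=O)OC)[C@]12C[C@@H](OC)C(O[Si](C)(C)C(C)(C)C)=C[C@H]1O[C@@H](c1cc(OC)c(OC)c(OC)c1)[C@@H]2C | intermediate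
18 | tert-butyl{[(2R,3R,3aR,5R,7aR)-5-methoxy-3-methyl-3a-(prop-2-en-1-yl)-2-(3,4,5-trimethoxyphenyl)-2,3,3a,4,5,7a-hexahydro-1-benzofuran-6-yl]oxy}dimethylsilane | C=CC[C@]12C[C@@H](OC)C(O[Si](C)(C)C(C)(C)C)=C[C@H]1O[C@@H](c1cc(OC)c(OC)c(OC)c1)[C@@H]2C | intermediate
19 | 7-(phenylselanyl) derivative of the saturated C6 ketone (configuration as in 18; C7 epimers) | C=CC[C@]12C[C@@H](OC)C(=O)C([Se]c3ccccc3)[C@H]1O[C@@H](c1cc(OC)c(OC)c(OC)c1)[C@@H]2C | intermediate (not isolated)
20 | selenoxide of 19 | C=CC[C@]12C[C@@H](OC)C(=O)C([Se](=O)c3ccccc3)[C@H]1O[C@@H](c1cc(OC)c(OC)c(OC)c1)[C@@H]2C | intermediate (not isolated)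
21 | (2R,3R,3aR,5R)-5-methoxy-3-methyl-3a-(prop-2-en-1-yl)-2-(3,4,5-trimethoxyphenyl)-3,3a,4,5-tetrahydro-1-benzofuran-6(2H)-one | C=CC[C@]12C[C@@H](OC)C(=O)C=C1O[C@@H](c1cc(OC)c(OC)c(OC)c1)[C@@H]2C | target

**Count and risks**
Total steps: 11. Longest linear sequence: 10 steps (steps 1, 2 and 4 to 11); step 3 is a one-step side branch.

Most likely to fail:

1. Step 6. The diene may add to the wrong face of the acrylate (the C3a epimer), or the silyloxy diene may hydrolyse or oligomerise before it cyclises. Fallback: the rings would be closed anionically. From 10, kinetic deprotonation of the methoxymethyl position with LiN(SiMe3)2 in THF at −78 °C should give the lithium dienolate F1. This would undergo an intramolecular double Michael addition (C5 to C4, then the ester enolate at C3a to C7a) in a lithium-chelated, differently organised transition state, giving the bicyclic lithium enolate F2. O-Silylation with tert-butyldimethylsilyl chloride and DMPU returns the route to 12.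

2. Step 2. The ester-deactivated boronate may add too slowly under the chiral acid, so that an uncatalysed background path erodes enantio- and diastereoselectivity. Fallback: 4 and 5 are heated without catalyst (PhMe, 90 °C), which should give the anti alcohol through the same chair transition state as the racemate, that is 6 together with its (3S,4S)-enantiomer F3. Acylative kinetic resolution follows, using benzotetramisole (the enantiomer that esterifies the (4S)-carbinol), isobutyric anhydride and iPr2NEt in CHCl3. This should convert F3 into the isobutyrate F4 and leave 6, which is separated by chromatography; the route is rejoined at 6.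

3. Step 11. The selenoxide may be unable to reach a syn arrangement with H7a, or selenium and the oxidant may attack the allyl group. Fallback: the unsaturation is introduced before any alkene is present. From 13, Saegusa–Ito oxidation (Pd(OAc)2, MeCN, rt) should give the hydroxymethyl enone F5, and Dess–Martin oxidation the keto aldehyde F6. CH2=CHMgBr at −78 °C should add to the aldehyde in preference to the vinylogous ester and give the allylic alcohol F7, and ClCO2Me with pyridine the allylic methyl carbonate F8. The palladium and formate conditions of step 10 then reduce F8 directly to 21.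

**Further compounds**
F1 | step 6 | lithium (Z)-dienolate of 10 | C=C(C(=O)OC(C)(C)C)[C@@H](C)[C@@H](O/C=C/C(O[Li])=C/OC)c1cc(OC)c(OC)c(OC)c1
F2 | step 6 | bicyclic lithium enolate (lithium analogue of 12) | CC(C)(C)OC(=O)[C@]12C[C@@H](OC)C(O[Li])=C[C@H]1O[C@@H](c1cc(OC)c(OC)c(OC)c1)[C@@H]2C
F3 | step 2 | tert-butyl (3S,4S)-4-hydroxy-3-methyl-2-methylidene-4-(3,4,5-trimethoxyphenyl)butanoate (antipode of 6 in the racemate) | C=C(C(=O)OC(C)(C)C)[C@H](C)[C@H](O)c1cc(OC)c(OC)c(OC)c1
F4 | step 2 | isobutyrate of F3 | C=C(C(=O)OC(C)(C)C)[C@H](C)[C@H](OC(=O)C(C)C)c1cc(OC)c(OC)c(OC)c1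
F5 | step 11 | (2R,3R,3aR,5R)-3a-(hydroxymethyl)-5-methoxy-3-methyl-2-(3,4,5-trimethoxyphenyl)-3,3a,4,5-tetrahydro-1-benzofuran-6(2H)-one | OC[C@]12C[C@@H](OC)C(=O)C=C1O[C@@H](c1cc(OC)c(OC)c(OC)c1)[C@@H]2C
F6 | step 11 | corresponding 3a-carbaldehyde (keto aldehyde) | O=C[C@]12C[C@@H](OC)C(=O)C=C1O[C@@H](c1cc(OC)c(OC)c(OC)c1)[C@@H]2C
F7 | step 11 | 3a-(1-hydroxyprop-2-en-1-yl) enone (carbinol epimers) | C=CC(O)[C@]12C[C@@H](OC)C(=O)C=C1O[C@@H](c1cc(OC)c(OC)c(OC)c1)[C@@H]2C
F8 | step 11 | methyl carbonate of F7 | C=CC(OC(=O)OC)[C@]12C[C@@H](OC)C(=O)C=C1O[C@@H](c1cc(OC)c(OC)c(OC)c1)[C@@H]2C
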